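3 questions are put to this flask, and we answer them from the earlier runs.

all flasks: free catalyst 50 µM

| charge | left-handed substrate | right-handed substrate | partner | remark | time |
|---|---|---|---|---|---|
| red | 0.50 mM | 0.50 mM | 0.67 mM | run made earlier |  |
| violet | 0.50 mM | 0.50 mM | 1.5 mM | run made earlier |  |
| grey | 0.25 mM | 0.25 mM | 1 mM | run made earlier |  |
| flask | 0.50 mM | 0.50 mM | 1.00 mM |  | 5.0 h |

- red (time / h: left-handed product / %, right-handed substrate / %): 0.833: 12.9, 39.9; 1.50: 13.7, 39.5; 2.50: 12.8, 39.4; 3.00: 12.2, 39.3
- violet (time / h: left-handed product / %, right-handed substrate / %): 0.417: 17.9, 38.2; 1.00: 17.8, 36.8; 2.00: 16.2, 37.7; 3.00: 17.4, 36.4
- grey (time / h: left-handed product / %, right-handed substrate / %): 0.250: 27.6, 27.9; 0.500: 27.9, 26.9; 1.33: 27.7, 28.1; 3.00: 27.8, 28.1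

(readings scatter by 0.5 percentage points)

- free catalyst is single-handed; left-handed substrate and right-handed substrate are mirror images of each other, charged as a racemate, each of them at the stated concentration
- the analysis behind the earlier runs scatters by 0.5 percentage points, standard deviation
- reactions considered so far: free catalyst + left-handed substrate <-> catalyst intermediate A; free catalyst + right-handed substrate <-> catalyst intermediate B; partner + catalyst intermediate A -> free catalyst + left-handed product; partner + catalyst intermediate B -> free catalyst + right-handed product; 2 partner -> self-condensation product
- the reaction counts as stopped when no species that holds the left-handed substrate and right-handed substrate together changes by six tenths of a point or more over the second half of the time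

* at 5.0 h, what has stopped the reaction, if anything has (no working catalyst is left / all of the left-handed substrate has reacted / the partner has run out first / it is still moving / forward and back rates have come level)
* how much left-handed product there is at 5.0 h, in percent of the left-handed substrate and right-handed substrate together charged
* how much right-handed substrate there is at 5.0 h, in percent of the left-handed substrate and right-handed substrate together charged

The red run is flat from its first reading at 0.833 h, within the scatter, and ends with right-handed substrate at 39.3% and left-handed product at 12.2%, so lack of substrate did not stop it. We therefore take T, the left-handed product plus what the right-handed substrate has lost, in percent of the total charged. Averaged over its readings, T is 23.4% in the red run. In the violet run it is 30.0%.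

But the partner charge rose by a factor of 2.24, and T by a factor of only 1.28. If self-condensation goes with the square of the partner and the catalyst cycle with its first power, the two rates cross at some partner level; above it the share of partner reaching product falls, and our reckoning has T growing with the logarithm of the charge. We therefore carry G, the rise of T per e-fold of partner charge at fixed catalyst and substrate, read off these two runs with their scatter: 8.3 percentage points. From the red run, our reckoning puts this flask at T = 26.7%.

The forecast says the partner has run out first, with left-handed product at 15.2% and right-handed substrate at 38.5%, holding that “the rest is consumed by self-condensation”.

In the flask at 5.0 h, the partner has run out first: partner stands at 0% as the limiting reagent, left-handed product at 15.3% and right-handed substrate at 38.4%.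

    free catalyst + left-handed substrate ⇌ catalyst intermediate A (K = 12200 /M, k = 1.39 × 10⁵ /M/s)
    free catalyst + right-handed substrate ⇌ catalyst intermediate B (K = 15800 /M, k = 38300 /M/s)
    partner + catalyst intermediate A → free catalyst + left-handed product (k = 543 /M/s)
    partner + catalyst intermediate B → free catalyst + right-handed product (k = 234 /M/s)
    2 partner → self-condensation product (k = 83.9 /M/s)

This flask's T is 26.9%, against 26.7% from G. Self-condensation is the main reason this flask stops short: with that step taken away, conversion of both substrates together goes from 28.7% to >99.9%. That conversion also counts substrate bound as catalyst intermediate A, which T does not; taking that bound part as unchanged, G adds 5.8 points for the flask with twice the partner and all other amounts held, giving 34.5%, and the conversion of that run stands at 35.0%.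

The earlier runs and the new flask were computed on assumed constants; noise was put on by code.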